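A small charge of substrate is slower in these two runs: the dawn run, with 0.17 M, still holds 52.5 % at 60.0 s, while the summer run, with 0.25 M, holds 17.1 %. The asked flask is the summer run itself, followed further.

| flask | substrate | remark | time |
|---|---|---|---|
| summer | 0.25 M | the very flask that is asked about, followed so far |  |
| dawn | 0.17 M | run made earlier |  |
| flask | 0.25 M |  | 5.0 min |

| run | time / s | substrate / % | product / % |
|---|---|---|---|
| summer | 20.0 | 94.0 | 4.7 |
| summer | 40.0 | 62.1 | 37.0 |
| summer | 60.0 | 17.1 | 82.4 |
| summer | 80.0 | 2.2 | 97.4 |
| summer | 90.0 | 0.1 | 99.1 |
| summer | 120 | 0 | 98.5 |
| dawn | 20.0 | 97.4 | 3.0 |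
| dawn | 40.0 | 82.5 | 17.0 |
| dawn | 60.0 | 52.5 | 48.8 |
| dawn | 80.0 | 20.1 | 80.3 |
| dawn | 90.0 | 11.5 | 88.6 |
| dawn | 120 | 1.6 | 98.8 |

(standard deviation of a reading: 0.5 percentage points)

- why nothing more happens at 5.0 min, or that something still does (forward and back rates have come level / it is still moving / all of the substrate has reacted)
- conversion of substrate at 5.0 min
- amount of product at 5.0 min, in percent of the substrate charged

- the reaction counts as stopped when no species that holds the substrate changes by six tenths of a point or more over the second half of the time

Both curves are S-shaped, as in autocatalysis, so I work in powers of ten. I take the common logarithm of product over substrate. In the summer run it climbs between 40.0 s and 60.0 s at the slope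

s = 0.0454 /s

and on that line it passes equal amounts at

t_c = 45.0 s

At the asked time that gives

Z = s (t − t_c) = 11.6

This is my decade count: the powers of ten by which I reckon product to stand above substrate in the summer flask at the asked time. I reckon a conversion of >99.9 %.

Is one number enough? I scale the slope by the charge, to 0.0309 /s for the dawn run, whose own crossing is 61.0 s. Its count at 120 s is then 1.82, so I expect 1.49 % substrate, and the reading is 1.6 %. The slope scaled by the charge serves for the dawn run, but the crossing remains a second reading for each run. The count is also a ratio: it gives a conversion if the sum of the two stays at the charge.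

The forecast says all of the substrate has reacted, with conversion 100 % and product 99.2 %, “allowing slight loss”. Its product figure stands below the conversion I reckon.

The flask gives 100 % conversion and 100 % product: all of the substrate has reacted. Substrate is already at 0 % at 2.50 min, and the change over the second half of the time is 0 percentage points.

    substrate + product → 2 product (k = 0.420 /M/s)
    substrate → product (k = 8.90 × 10⁻⁴ /s)

The count of 11.6 for this flask exceeds the count at 2.0 min, which is 3.41. That smaller count reckons substrate at 0.0392 %. The same flask left until 2.0 min holds 0.0360 %.

Readings and results are simulated on assumed constants; scatter was added.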